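The south-east run slows where the south-west run does not: after 4.00 h it still holds 32.1% of its Z, against 0% in the south-west run.

| setting | south-east | south-west | maple | ash | alder |
|---|---|---|---|---|---|
| Z | 11 mM | 11 mM | 11 mM | 11 mM | 11 mM |
| G | 19 mM | 92 mM | 33.0 mM | 66.0 mM | 130 mM |
| L | 0.22 mM | 0.22 mM | 0.220 mM | 0.220 mM | 0.220 mM |
| remark | run made earlier | run made earlier |  |  |  |
| time |  |  | 4.0 h | 4.0 h | 4.0 h |

| run | time / h | Z / % | X / % |
|---|---|---|---|
| south-east | 1.00 | 62.3 | 35.4 |
| south-east | 2.00 | 46.8 | 50.9 |
| south-east | 3.00 | 37.9 | 60.0 |
| south-east | 4.00 | 32.1 | 65.4 |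
| south-west | 1.00 | 8.8 | 89.7 |
| south-west | 2.00 | 0.7 | 97.4 |
| south-west | 3.00 | 0.6 | 97.4 |
| south-west | 4.00 | 0 | 97.7 |

(scatter of a reading: 0.3 percentage points)

- part of the Z that has reacted at the end, maple
- part of the Z that has reacted at the end, ash
- part of the Z that has reacted at the end, alder
- what raising the concentration of G from its lowest to its highest value here does to the part of the Z that has reacted (changes below 5 percentage points count as none) (it falls / no change / it rises)

In the south-east run, Z falls by 0.286 h⁻¹ in relative terms between the first two readings, with about 5.00 mM of Z reacted, and by 0.166 h⁻¹ between the last two, with 7.15 mM reacted. If this loss follows free G, the line through both points reaches zero at a read 10.1 mM of Z reacted, so each Z costs, as a reading, 1.88 G, with a rate constant read as 29.7 M⁻¹ h⁻¹.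

Two amounts then matter: the G charged and the G demand, the G that the whole Z charge consumes at this read cost, 20.6 mM. South-east lies below the demand, so of Z and G, G is the limiting reagent there. Maple lies above it, at 1.60 times the demand, so of these two Z is limiting in maple. My second-order reckoning, with G falling at this cost, gives maple 89.9% reacted.

The forecast gives 88% (82% to 93%) for maple, 99% for ash and 100% for alder, and says it rises. It reads the slowing differently: "Catalyst decay or product inhibition remains".

The flasks give 90.2%, 99.7% and >99.9%; it rises, by 9.8 percentage points.

    Z + G → E + X (k = 30.9 M⁻¹ h⁻¹)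
    G + E ⇌ J, settled at all times (K = 10000 M⁻¹)
    Z + L → D (k = 16600 M⁻¹ h⁻¹)
    G + E ⇌ Q, settled at all times (K = 43.3 M⁻¹)

In alder, the step of Z with L did half its turnover within 0.231 min, and L stands at 0% at the end. The step of Z with G did half by 0.181 h and 94% by 0.800 h, while E took up G into J, which ends at 10.7 mM. The forecast for ash, whose range ends low at 96.5%, would be wrong if the answer moved by 5 points, and the answer for ash has moved that far at 39.2 mM of G, or at 1.86 h, the other settings held. A neighbour like alder with 32 mM of G stands at 1.55 times the demand, and the same reckoning gives 89.0%; computed, it reaches 89.3%.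

The readings are calculated with constants of no real substance, and the scatter is random.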